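**Retrosynthetic overview**
- Key disconnection: the C3(=O)–C4 bond of the central pentan-3-one. Forward, the (R)-2-(pyranonyl)propanoic acid of the pentyl half is joined to a lateral C(sp3)–H bond of symmetric 2,6-diethyl-3,5-dimethyl-4-pyranone by hydrogen-atom abstraction and radical capture at an acyl-nickel species, which also sets the (S) centre.
- The (R) centre comes from Evans methylation of a pyranonyl-acetyl imide, made by lateral lithiation/carboxylation of 2,3,5-trimethyl-6-pentyl-4-pyranone.
- Ring order: ring A (pentyl pyranone) first, by mixed polyphosphoric acid condensation of 3-pentanone with acetic and hexanoic acid; ring B (ethyl pyranone) separately from 3-pentanone and two equivalents of propanoic acid; the two finished rings are joined in the last step.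

Assumption: the sense of induction of the nickel/bis(oxazoline) catalyst in step 6 is taken by analogy with benzylic acylations; the ligand is written as (S,S), and its antipode is used if a model run shows the opposite sense.

Step 1
Reactants: 1 3-pentanone; 2 acetic acid; 3 hexanoic acid
Product: 5 2,3,5-trimethyl-6-pentyl-4H-pyran-4-one, via triketone 4 (not isolated)
Conditions: polyphosphoric acid, 130 °C, 3 h (1 : 2 : 3 = 1 : 1.5 : 1.5); chromatography
Reagents that add atoms: none
Why: Polyphosphoric acid promotes two successive C-acylations of the ketone, one by each acid at each α-carbon, to triketone 4 and then its cyclodehydration to ring A (classical γ-pyranone synthesis from a ketone and carboxylic acids); the mixed product is the statistically favoured one (about half of the pyranone formed), is separated easily from the two symmetric pyranones that differ from it by four carbons each, and carries no stereocentre.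

Step 2
Reactants: 5 2,3,5-trimethyl-6-pentyl-4H-pyran-4-one
Product: 9 (R)-4-benzyl-3-[2-(3,5-dimethyl-4-oxo-6-pentyl-4H-pyran-2-yl)acetyl]oxazolidin-2-one, via lithium dienolate 6 (not isolated), via lithium carboxylate 7 (not isolated), via mixed pivalic anhydride 8 (not isolated)
Conditions: LiN(i-Pr)2 (1.05 equiv), THF, −78 °C; CO2 (g), −78 to 0 °C, then Ar purge; t-BuCOCl, 0 °C; (R)-4-benzyl-2-oxazolidinone, Et3N, 0 °C to rt
Reagents that add atoms: LiN(i-Pr)2 (lithium diisopropylamide) CC(C)N([Li])C(C)C (Li, in 6 and 7 only); carbon dioxide O=C=O; pivaloyl chloride CC(C)(C)C(Cl)=O (in 8 only); (R)-4-benzyl-2-oxazolidinone O=C1N[C@H](Cc2ccccc2)CO1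
Why: Kinetic deprotonation with the hindered amide base takes the unhindered C2 methyl group in preference to the α-methylene of the pentyl chain (the C3 and C5 methyl groups are not acidified), the vinylogous enolate is carboxylated at its exocyclic carbon, and the carboxylate is carried without isolation through the mixed pivalic anhydride into the N-acyl oxazolidinone, helped by the LiCl formed in the flask (lateral lithiation–carboxylation followed by Evans mixed-anhydride acylation); the only stereocentre is that of the auxiliary.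

Step 3
Reactants: 9 (R)-4-benzyl-3-[2-(3,5-dimethyl-4-oxo-6-pentyl-4H-pyran-2-yl)acetyl]oxazolidin-2-one
Product: 11 (R)-4-benzyl-3-[(R)-2-(3,5-dimethyl-4-oxo-6-pentyl-4H-pyran-2-yl)propanoyl]oxazolidin-2-one, via sodium enolate 10 (not isolated)
Conditions: NaN(SiMe3)2 (1.05 equiv), THF, −78 °C; MeI (5 equiv), −78 °C; AcOH quench at −78 °C
Reagents that add atoms: NaN(SiMe3)2 (sodium bis(trimethylsilyl)amide) C[Si](C)(C)N([Na])[Si](C)(C)C (Na, in 10 only); iodomethane CI
Why: The chelated (Z)-sodium enolate is methylated on the face opposite the benzyl group of the (R)-auxiliary (Evans asymmetric alkylation), which sets the new centre as R, as for arylacetyl imides (dr of about 10:1 or better expected, minor diastereomer removed by chromatography).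

Step 4
Reactants: 11 (R)-4-benzyl-3-[(R)-2-(3,5-dimethyl-4-oxo-6-pentyl-4H-pyran-2-yl)propanoyl]oxazolidin-2-one
Product: 13 (R)-2-(3,5-dimethyl-4-oxo-6-pentyl-4H-pyran-2-yl)propanoic acid, via peroxy acid 12 (not isolated)
Conditions: LiOH, H2O2, THF/H2O 3:1, 0 °C; aq. Na2SO3; 1 M HCl to pH 3 at 0 °C; used at once
Reagents that add atoms: hydrogen peroxide OO (both O in 12, one O kept in 13)
Why: The hydroperoxide anion attacks the exocyclic imide carbonyl selectively and is too weak a base to enolise the acidic α-centre at 0 °C, and sulfite reduces the peroxy acid to the acid (Evans auxiliary cleavage with LiOH/H2O2), so the R centre is kept; the acid is a vinylogous β-keto acid and is therefore kept cold.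

Step 5
Reactants: 1 3-pentanone; 14 propanoic acid
Product: 16 2,6-diethyl-3,5-dimethyl-4H-pyran-4-one, via triketone 15 (not isolated)
Conditions: polyphosphoric acid, 130 °C, 3 h (1 : 14 = 1 : 2.5)
Reagents that add atoms: propanoic acid CCC(=O)O (second equivalent of 14; its propanoyl unit becomes the second ring carbon bearing an ethyl group)
Why: Two molecules of 14 are consumed per molecule of 1, one acylating each α-carbon of the ketone to give triketone 15, which cyclodehydrates to ring B (the same polyphosphoric acid γ-pyranone synthesis as in step 1, now with a single acid); the product is symmetric, so its four lateral methylene hydrogens are equivalent, and it has no stereocentre.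

Step 6
Reactants: 13 (R)-2-(3,5-dimethyl-4-oxo-6-pentyl-4H-pyran-2-yl)propanoic acid; 16 2,6-diethyl-3,5-dimethyl-4H-pyran-4-one (6 equiv, excess recovered)
Product: 18 (2R,4S)-2-(3,5-dimethyl-4-oxo-6-pentyl-4H-pyran-2-yl)-4-(6-ethyl-3,5-dimethyl-4-oxo-4H-pyran-2-yl)pentan-3-one (CNP0268096.2), via mixed carbonic anhydride 17 (not isolated)
Conditions: dimethyl dicarbonate (2 equiv), K2HPO4 (1 equiv), NiBr2·glyme (10 mol %), (S,S)-Ph-BOX [2,2'-(propane-2,2-diyl)bis((4S)-4-phenyl-4,5-dihydrooxazole), 12 mol %], Ir[dF(CF3)ppy]2(dtbbpy)PF6 (2 mol %), PhH/MeCN 9:1, 450 nm LEDs, 15 °C, 24 h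
Reagents that add atoms: dimethyl dicarbonate COC(=O)OC(=O)OC (its methoxycarbonyl group is in 17 only; 18 takes no atoms from it)
Why: Proposed new method: mixed anhydride 17 adds oxidatively to zerovalent nickel, a bromine atom released under photoredox conditions from the bromide bound to nickel (from NiBr2·glyme) abstracts a weak secondary lateral C–H of 16 (a vinylogous α-keto position, favoured over the primary ring-methyl C–H bonds and statistically over the pentyl α-CH2 of the acid because 16 is in excess), the planar radical is captured by the chiral acyl-nickel species and reductive elimination from trivalent nickel forms the C3–C4 bond with the ligand fixing the new centre as S, while the R centre of the acyl unit is not involved and the only base is weak and heterogeneous; closest known reaction type: photoredox/nickel dual-catalysed enantioselective benzylic C–H acylation of ethylarenes with carboxylic acids activated in situ.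

**Compound list**
1 | 3-pentanone | CCC(=O)CC | starting material
2 | acetic acid | CC(=O)O | starting material
3 | hexanoic acid | CCCCCC(=O)O | starting material
4 | 3,5-dimethylundecane-2,4,6-trione (stereoisomer mixture) | CC(=O)C(C)C(=O)C(C)C(=O)CCCCC | intermediate
5 | 2,3,5-trimethyl-6-pentyl-4H-pyran-4-one | CCCCCc1oc(C)c(C)c(=O)c1C | intermediate
6 | lithium 3,5-dimethyl-2-methylidene-6-pentyl-2H-pyran-4-olate | C=C1OC(CCCCC)=C(C)C(O[Li])=C1C | intermediate
7 | lithium 2-(3,5-dimethyl-4-oxo-6-pentyl-4H-pyran-2-yl)acetate | [Li+].[O-]C(=O)Cc1oc(CCCCC)c(C)c(=O)c1C | intermediate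
8 | 2-(3,5-dimethyl-4-oxo-6-pentyl-4H-pyran-2-yl)acetic pivalic anhydride | CC(C)(C)C(=O)OC(=O)Cc1oc(CCCCC)c(C)c(=O)c1C | intermediate
9 | (R)-4-benzyl-3-[2-(3,5-dimethyl-4-oxo-6-pentyl-4H-pyran-2-yl)acetyl]oxazolidin-2-one | CCCCCc1oc(CC(=O)N2[C@H](Cc3ccccc3)COC2=O)c(C)c(=O)c1C | intermediate
10 | sodium (Z)-enolate of 9 | CCCCCc1oc(/C=C(\O[Na])N2[C@H](Cc3ccccc3)COC2=O)c(C)c(=O)c1C | intermediate
11 | (R)-4-benzyl-3-[(R)-2-(3,5-dimethyl-4-oxo-6-pentyl-4H-pyran-2-yl)propanoyl]oxazolidin-2-one | CCCCCc1oc([C@@H](C)C(=O)N2[C@H](Cc3ccccc3)COC2=O)c(C)c(=O)c1C | intermediate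
12 | (R)-2-(3,5-dimethyl-4-oxo-6-pentyl-4H-pyran-2-yl)propaneperoxoic acid | CCCCCc1oc([C@@H](C)C(=O)OO)c(C)c(=O)c1C | intermediate
13 | (R)-2-(3,5-dimethyl-4-oxo-6-pentyl-4H-pyran-2-yl)propanoic acid | CCCCCc1oc([C@@H](C)C(=O)O)c(C)c(=O)c1C | intermediate
14 | propanoic acid | CCC(=O)O | starting material
15 | 4,6-dimethylnonane-3,5,7-trione (stereoisomer mixture) | CCC(=O)C(C)C(=O)C(C)C(=O)CC | intermediate
16 | 2,6-diethyl-3,5-dimethyl-4H-pyran-4-one | CCc1oc(CC)c(C)c(=O)c1C | intermediate
17 | (R)-2-(3,5-dimethyl-4-oxo-6-pentyl-4H-pyran-2-yl)propanoic methyl carbonic anhydride | CCCCCc1oc([C@@H](C)C(=O)OC(=O)OC)c(C)c(=O)c1C | intermediate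
18 | (2R,4S)-2-(3,5-dimethyl-4-oxo-6-pentyl-4H-pyran-2-yl)-4-(6-ethyl-3,5-dimethyl-4-oxo-4H-pyran-2-yl)pentan-3-one | CCCCCc1oc([C@@H](C)C(=O)[C@@H](C)c2oc(CC)c(C)c(=O)c2C)c(C)c(=O)c1C | target

**Count**
Total steps: 6. Longest linear sequence: 5 (steps 1, 2, 3, 4, 6); step 5 is a one-step side branch.

**Steps most likely to fail, with fallbacks**

Step 6 is the riskiest. Hydrogen abstraction may also occur at other lateral or ring-methyl C–H bonds, the α-branched acyl donor may turn over slowly, and the labile centres may epimerise. The fallback replaces C–H abstraction by halogen-atom abstraction under base-free reductive conditions; it sets out from 16 and 13 and comes back at 18. Pyranone 16 is deprotonated (LiN(i-Pr)2, THF, −78 °C) to lithium 6-ethyl-2-ethylidene-3,5-dimethyl-2H-pyran-4-olate F1, which C2Cl6 chlorinates to racemic 2-(1-chloroethyl)-6-ethyl-3,5-dimethyl-4H-pyran-4-one F2. Acid 13 is turned under neutral conditions (1-chloro-N,N,2-trimethylprop-1-en-1-amine, CH2Cl2, 0 °C) into (R)-2-(3,5-dimethyl-4-oxo-6-pentyl-4H-pyran-2-yl)propanoyl chloride F3. F2 and F3 are joined by nickel-catalysed enantioconvergent reductive acyl cross-coupling (NiCl2·glyme, (S,S)-Ph-BOX, Mn powder, 2,6-dimethylbenzoic acid, 3 Å sieves, DMA/THF, 20 °C), in which the lateral radical from F2 is captured by the chiral acyl-nickel species to give 18.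

Step 2 is second. The lateral lithiation may not discriminate well enough between the methyl group and the pentyl α-CH2, and the telescoped carboxylation/acylation may give a poor yield. The fallback builds the acetyl-imide arm on a symmetric pyranone and adds the butyl group afterwards under acidity control; it sets out from 1 and 2 and comes back at 9. Condensation of 1 with two equivalents of 2 alone (polyphosphoric acid, 130 °C) gives 2,3,5,6-tetramethyl-4H-pyran-4-one F4, whose two lateral methyl groups are equivalent. The reagent sequence of step 2 leads through lithium 3,5,6-trimethyl-2-methylidene-2H-pyran-4-olate F5, lithium 2-(3,5,6-trimethyl-4-oxo-4H-pyran-2-yl)acetate F6 and 2-(3,5,6-trimethyl-4-oxo-4H-pyran-2-yl)acetic pivalic anhydride F7 to (R)-4-benzyl-3-[2-(3,5,6-trimethyl-4-oxo-4H-pyran-2-yl)acetyl]oxazolidin-2-one F8. Two equivalents of LiN(i-Pr)2 (THF, −78 °C) then give the dilithiated imide (Z-enolate plus 6-lithiomethyl group) F9. 1-Iodobutane (1 equiv) alkylates only the more basic terminal carbanion, and an acetic acid quench gives 9.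

Step 4 is third. The doubly activated α-centre may lose configuration in basic peroxide, or the free acid may decarboxylate during acidic isolation. The fallback replaces hydrolysis by non-basic transesterification and neutral hydrogenolysis; it sets out from 11 and comes back at 13. Lewis-acid-catalysed alcoholysis of 11 (BnOH, Sm(OTf)3, CH2Cl2, rt) gives benzyl (R)-2-(3,5-dimethyl-4-oxo-6-pentyl-4H-pyran-2-yl)propanoate F10 and returns the auxiliary. Hydrogenolysis (H2 1 atm, Pd/C, EtOAc, rt; the tetrasubstituted pyranone double bonds are inert) releases 13 in neutral solution, which is filtered and taken directly into step 6.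

**Further compounds**
F1 | step 6 | lithium 6-ethyl-2-ethylidene-3,5-dimethyl-2H-pyran-4-olate | CC=C1OC(CC)=C(C)C(O[Li])=C1C
F2 | step 6 | racemic 2-(1-chloroethyl)-6-ethyl-3,5-dimethyl-4H-pyran-4-one | CCc1oc(C(C)Cl)c(C)c(=O)c1C
F3 | step 6 | (R)-2-(3,5-dimethyl-4-oxo-6-pentyl-4H-pyran-2-yl)propanoyl chloride | CCCCCc1oc([C@@H](C)C(Cl)=O)c(C)c(=O)c1C
F4 | step 2 | 2,3,5,6-tetramethyl-4H-pyran-4-one | Cc1oc(C)c(C)c(=O)c1C
F5 | step 2 | lithium 3,5,6-trimethyl-2-methylidene-2H-pyran-4-olate | C=C1OC(C)=C(C)C(O[Li])=C1C
F6 | step 2 | lithium 2-(3,5,6-trimethyl-4-oxo-4H-pyran-2-yl)acetate | [Li+].[O-]C(=O)Cc1oc(C)c(C)c(=O)c1C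
F7 | step 2 | 2-(3,5,6-trimethyl-4-oxo-4H-pyran-2-yl)acetic pivalic anhydride | CC(C)(C)C(=O)OC(=O)Cc1oc(C)c(C)c(=O)c1C
F8 | step 2 | (R)-4-benzyl-3-[2-(3,5,6-trimethyl-4-oxo-4H-pyran-2-yl)acetyl]oxazolidin-2-one | Cc1oc(CC(=O)N2[C@H](Cc3ccccc3)COC2=O)c(C)c(=O)c1C
F9 | step 2 | dilithiated imide (Z-enolate plus 6-lithiomethyl group) | [Li]Cc1oc(/C=C(\O[Li])N2[C@H](Cc3ccccc3)COC2=O)c(C)c(=O)c1C
F10 | step 4 | benzyl (R)-2-(3,5-dimethyl-4-oxo-6-pentyl-4H-pyran-2-yl)propanoate | CCCCCc1oc([C@@H](C)C(=O)OCc2ccccc2)c(C)c(=O)c1C
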